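**Retrosynthetic overview** (prostanoid numbering: ester carbon C1, ring C8–C12, C9 ketone, C10–Cl, C12–OAc)

1. Late bonds: acetate for MOM at C12; C7=C8 by aldol condensation of a 2-chloro-4-alkoxycyclopentenone with methyl (Z)-7-oxohept-5-enoate; C14=C15 by Z-selective Wittig reaction of a ring-bound CH2CHO group.
2. Key disconnection C9–C10: the chlorinated keto aldehyde is an isomer of an achiral, mirror-symmetric dialdehyde, 3-(chloroethynyl)-3-(methoxymethoxy)pentanedial. A chiral cationic rhodium catalyst adds one aldehyde C–H across the chloroalkyne (trans hydroacylation), which closes the ring, puts the ketone on C9 and Cl on C10, and turns C12 into the stereocentre.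
3. Enabling feature: C12, the only stereocentre and a fully substituted carbinol carbon of ring C8–C12, carries two CH2 groups (ring C8, chain C13) that each lead to a carbon at the aldehyde oxidation level (C9, C14). Its third carbon, C11, forms with C10(Cl) a chloroalkyne at the alkene stage, so C9–C8–C12–C11–C10 is a 4-alkynal with two enantiotopic arms.
4. The dialdehyde comes from double ozonolysis of a diallyl(chloroethynyl)carbinol MOM ether, built from ethyl 3-(trimethylsilyl)propiolate and two equivalents of allylmagnesium bromide.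
5. Ring order: the cyclopentenone is the only ring and is formed in the key step.

Key step: step 5

Remark: which enantiotopic arm a given catalyst antipode selects cannot be predicted with certainty; the (R)-Tol-BINAP complex is written, and the (S)-ligand is used if it gives the mirror image.

**Route**

Step 1
Reactants: 1 ethyl 3-(trimethylsilyl)prop-2-ynoate; 2 allylmagnesium bromide
Product: 4 4-ethynylhepta-1,6-dien-4-ol, via trimethylsilyl carbinol 3 (not isolated)
Conditions: 2 (2.4 equiv), Et2O, −78 to 0 °C; then MeOH, K2CO3, rt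
Reagents that add atoms: allylmagnesium bromide, C=CC[Mg]Br
Why: Double 1,2-addition of the allyl Grignard reagent to the ester (allyl reagents attack ynoates and ynones at the carbonyl carbon) gives the tertiary alkoxide, and K2CO3/MeOH then protodesilylates the alkyne; no stereocentre arises because the two allyl groups are identical.

Step 2
Reactants: 4 4-ethynylhepta-1,6-dien-4-ol; 5 chloromethyl methyl ether
Product: 6 4-ethynyl-4-(methoxymethoxy)hepta-1,6-diene
Conditions: 5, iPr2NEt, Bu4NI (cat.), CH2Cl2, 40 °C
Reagents that add atoms: chloromethyl methyl ether, COCCl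
Why: O-alkylation of the tertiary propargylic alcohol (Williamson-type MOM protection) gives an acetal ether that survives BuLi, ozone and enolates and keeps a Lewis-basic ether oxygen on the carbinol carbon for the rhodium step.

Step 3
Reactants: 6 4-ethynyl-4-(methoxymethoxy)hepta-1,6-diene; 7 N-chlorosuccinimide
Product: 9 4-(chloroethynyl)-4-(methoxymethoxy)hepta-1,6-diene, via lithium acetylide 8 (not isolated)
Conditions: n-BuLi, THF, −78 °C; then 7, −78 to 0 °C
Reagents that add atoms: N-chlorosuccinimide, O=C1CCC(=O)N1Cl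
Why: Deprotonation of the terminal alkyne and electrophilic chlorination of the lithium acetylide is the standard route to 1-chloroalkynes, and nothing else in 6 is acidic enough for n-BuLi at −78 °C.

Step 4
Reactants: 9 4-(chloroethynyl)-4-(methoxymethoxy)hepta-1,6-diene; 10 ozone
Product: 11 3-(chloroethynyl)-3-(methoxymethoxy)pentanedial
Conditions: O3, CH2Cl2, −78 °C (Sudan red 7B end point); then PPh3, −78 °C to rt; used without long storage
Reagents that add atoms: ozone, [O-][O+]=O
Why: Ozonolysis with reductive work-up cleaves the two electron-rich terminal alkenes much faster than the electron-poor chloroalkyne and gives the two enantiotopic formylmethyl arms.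

Step 5
Reactants: 11 3-(chloroethynyl)-3-(methoxymethoxy)pentanedial
Product: 12 2-[(1S)-3-chloro-1-(methoxymethoxy)-4-oxocyclopent-2-en-1-yl]acetaldehyde
Conditions: [Rh(nbd)((R)-Tol-BINAP)]BF4 (5–10 mol %, nbd removed with H2 beforehand), CH2Cl2, rt, slow addition of 11
Reagents that add atoms: none
Why: Proposed new method: oxidative addition of one aldehyde C–H bond to the cationic monovalent rhodium centre, which is held by the ether oxygen and the alkyne, gives an acylrhodium hydride; hydride transfer to the proximal alkyne carbon and isomerisation give a six-membered acyl(α-chloroalkenyl)rhodacycle, and C–C reductive elimination joins the acyl carbon to the chlorine-bearing carbon (net trans hydroacylation). The closest known reaction type is the rhodium-bisphosphine-catalysed trans hydroacylation of 4-alkynals to cyclopent-2-enones, including kinetic resolution and desymmetrisation of 3-alkoxy-4-alkynals with a fully substituted C3; new here are the 1-chloroalkyne as acceptor and the choice between two enantiotopic formylmethyl arms. The single ring closes in a formal 5-endo-dig mode, the only one open to a 4-alkynal, since bonding to the proximal alkyne carbon would give a cyclobutanone. The carbinol carbon becomes the stereocentre under catalyst control: the chiral bisphosphine decides which arm undergoes C–H activation, the same discrimination that underlies the known kinetic resolution of the corresponding racemates. The step needs group selectivity between the arms and chemoselectivity for C–H activation over C–Cl insertion or β-chloride loss; chelation by the MOM ether oxygen, the strong C(sp)–Cl bond and the α-chloroalkenyl nature of the final rhodacycle (no β-chloride) should secure them. The second aldehyde of 12 has no alkyne left to reach, and in the known resolutions an uncyclised aldehyde survives the catalyst.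

Step 6
Reactants: 12 2-[(1S)-3-chloro-1-(methoxymethoxy)-4-oxocyclopent-2-en-1-yl]acetaldehyde; 13 hexyltriphenylphosphonium bromide
Product: 15 (4S)-2-chloro-4-(methoxymethoxy)-4-[(2Z)-oct-2-en-1-yl]cyclopent-2-en-1-one, via hexylidenetriphenylphosphorane 14 (not isolated)
Conditions: 13, NaHMDS, THF, 0 °C; then slow addition of the ylide (1.0 equiv) to 12, THF, −78 to −30 °C
Reagents that add atoms: hexyltriphenylphosphonium bromide, CCCCCC[P+](c1ccccc1)(c1ccccc1)c1ccccc1.[Br-]
Why: Salt-free Wittig reaction of a non-stabilised ylide with an aliphatic aldehyde at low temperature gives the (Z)-alkene under kinetic control and leaves the less electrophilic enone carbonyl alone; the stereocentre is not involved.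

Step 7
Reactants: 16 methyl 7-hydroxyhept-5-ynoate
Product: 17 methyl (5Z)-7-hydroxyhept-5-enoate
Conditions: H2 (1 atm), Pd/CaCO3 poisoned with Pb(OAc)2 (Lindlar catalyst), quinoline, EtOAc, rt
Reagents that add atoms: none
Why: Lindlar semi-hydrogenation adds H2 syn to the alkyne and stops at the (Z)-alkene.

Step 8
Reactants: 17 methyl (5Z)-7-hydroxyhept-5-enoate
Product: 18 methyl (5Z)-7-oxohept-5-enoate
Conditions: Dess–Martin periodinane, NaHCO3, CH2Cl2, 0 °C; used at once
Reagents that add atoms: none
Why: Buffered Dess–Martin oxidation converts the allylic alcohol to the enal under neutral conditions that should not isomerise the (Z)-double bond.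

Step 9
Reactants: 15 (4S)-2-chloro-4-(methoxymethoxy)-4-[(2Z)-oct-2-en-1-yl]cyclopent-2-en-1-one; 18 methyl (5Z)-7-oxohept-5-enoate
Product: 20 methyl (5Z)-7-[(5S)-3-chloro-5-(methoxymethoxy)-5-[(2Z)-oct-2-en-1-yl]-2-oxocyclopent-3-en-1-yl]-7-hydroxyhept-5-enoate (mixture of diastereomers at C7 and C8), via lithium enolate 19 (not isolated)
Conditions: LDA, THF, −78 °C; then 18, −78 °C; sat. aq. NH4Cl at −78 °C
Reagents that add atoms: methyl (5Z)-7-oxohept-5-enoate, COC(=O)CCC/C=C\C=O
Why: LDA can deprotonate only the ring CH2 (the other α-carbon is the chlorinated sp2 carbon and the γ-carbon is fully substituted), and the lithium enolate adds to the aldehyde in a directed aldol addition; the two new stereocentres form unselectively and are both removed in step 10.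

Step 10
Reactants: 20 aldol adduct (name as in step 9); 21 methanesulfonyl chloride
Product: 23 methyl (5Z,7E)-7-[(5R)-3-chloro-5-(methoxymethoxy)-5-[(2Z)-oct-2-en-1-yl]-2-oxocyclopent-3-en-1-ylidene]hept-5-enoate, via secondary mesylate 22 (not isolated)
Conditions: 21, Et3N (excess), CH2Cl2, −20 °C to rt
Reagents that add atoms: none
Why: Mesylation of the secondary alcohol and E1cB elimination through the enolate should give the cross-conjugated dienone as the (7E) isomer, the usual outcome for 2-alkylidenecyclopentenones, in which the vinylic hydrogen and not the chain lies beside the carbonyl oxygen.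

Step 11
Reactants: 23 MOM-protected dienone (name as in step 10); 24 bromodimethylborane
Product: 26 methyl (5Z,7E)-7-[(5R)-3-chloro-5-hydroxy-5-[(2Z)-oct-2-en-1-yl]-2-oxocyclopent-3-en-1-ylidene]hept-5-enoate, via bromomethyl ether 25 (not isolated)
Conditions: 24 (3 equiv), CH2Cl2, −78 °C; then THF/sat. aq. NaHCO3
Reagents that add atoms: none
Why: Lewis acid-assisted acetal cleavage at the methoxy oxygen gives a bromomethyl ether that hydrolyses on bicarbonate work-up; the C12–O bond is never broken, so the configuration is retained.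

Step 12
Reactants: 26 tertiary alcohol (name as in step 11); 27 acetic anhydride
Product: 28 methyl (5Z,7E)-7-[(5R)-5-acetoxy-3-chloro-5-[(2Z)-oct-2-en-1-yl]-2-oxocyclopent-3-en-1-ylidene]hept-5-enoate (the target; prostanoid name methyl (5Z,7E,12R,14Z)-12-acetoxy-10-chloro-9-oxoprosta-5,7,10,14-tetraenoate)
Conditions: 27, DMAP, Et3N, CH2Cl2, rt
Reagents that add atoms: acetic anhydride, CC(=O)OC(C)=O
Why: DMAP-catalysed acylation of the tertiary alcohol (Steglich-type) leaves the C–O bond at the stereocentre untouched.

**Compound list**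

1 | ethyl 3-(trimethylsilyl)prop-2-ynoate | CCOC(=O)C#C[Si](C)(C)C | starting material
2 | allylmagnesium bromide | C=CC[Mg]Br | starting material
3 | 4-[(trimethylsilyl)ethynyl]hepta-1,6-dien-4-ol (bromomagnesium alkoxide in the flask) | C=CCC(O)(CC=C)C#C[Si](C)(C)C | intermediate
4 | 4-ethynylhepta-1,6-dien-4-ol | C=CCC(O)(CC=C)C#C | intermediate
5 | chloromethyl methyl ether | COCCl | starting material
6 | 4-ethynyl-4-(methoxymethoxy)hepta-1,6-diene | C=CCC(OCOC)(CC=C)C#C | intermediate
7 | N-chlorosuccinimide | O=C1CCC(=O)N1Cl | starting material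
8 | lithium acetylide of 6 | C=CCC(OCOC)(CC=C)C#C[Li] | intermediate
9 | 4-(chloroethynyl)-4-(methoxymethoxy)hepta-1,6-diene | C=CCC(OCOC)(CC=C)C#CCl | intermediate
10 | ozone | [O-][O+]=O | starting material
11 | 3-(chloroethynyl)-3-(methoxymethoxy)pentanedial | O=CCC(OCOC)(CC=O)C#CCl | intermediate
12 | 2-[(1S)-3-chloro-1-(methoxymethoxy)-4-oxocyclopent-2-en-1-yl]acetaldehyde | O=CC[C@@]1(OCOC)C=C(Cl)C(=O)C1 | intermediate
13 | hexyltriphenylphosphonium bromide | CCCCCC[P+](c1ccccc1)(c1ccccc1)c1ccccc1.[Br-] | starting material
14 | hexylidenetriphenylphosphorane | CCCCCC=P(c1ccccc1)(c1ccccc1)c1ccccc1 | intermediate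
15 | (4S)-2-chloro-4-(methoxymethoxy)-4-[(2Z)-oct-2-en-1-yl]cyclopent-2-en-1-one | CCCCC/C=C\C[C@@]1(OCOC)C=C(Cl)C(=O)C1 | intermediate
16 | methyl 7-hydroxyhept-5-ynoate | COC(=O)CCCC#CCO | starting material
17 | methyl (5Z)-7-hydroxyhept-5-enoate | COC(=O)CCC/C=C\CO | intermediate
18 | methyl (5Z)-7-oxohept-5-enoate | COC(=O)CCC/C=C\C=O | intermediate
19 | lithium enolate of 15 | CCCCC/C=C\C[C@@]1(OCOC)C=C(Cl)C(O[Li])=C1 | intermediate
20 | methyl (5Z)-7-[(5S)-3-chloro-5-(methoxymethoxy)-5-[(2Z)-oct-2-en-1-yl]-2-oxocyclopent-3-en-1-yl]-7-hydroxyhept-5-enoate (C7/C8 diastereomers) | CCCCC/C=C\C[C@@]1(OCOC)C=C(Cl)C(=O)C1C(O)/C=C\CCCC(=O)OC | intermediate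
21 | methanesulfonyl chloride | CS(=O)(=O)Cl | starting material
22 | 7-O-methanesulfonate of 20 | CCCCC/C=C\C[C@@]1(OCOC)C=C(Cl)C(=O)C1C(OS(C)(=O)=O)/C=C\CCCC(=O)OC | intermediate
23 | methyl (5Z,7E)-7-[(5R)-3-chloro-5-(methoxymethoxy)-5-[(2Z)-oct-2-en-1-yl]-2-oxocyclopent-3-en-1-ylidene]hept-5-enoate | CCCCC/C=C\C[C@@]1(OCOC)C=C(Cl)C(=O)/C1=C/C=C\CCCC(=O)OC | intermediate
24 | bromodimethylborane | CB(C)Br | starting material
25 | bromomethyl ether of 26 | CCCCC/C=C\C[C@@]1(OCBr)C=C(Cl)C(=O)/C1=C/C=C\CCCC(=O)OC | intermediate
26 | methyl (5Z,7E)-7-[(5R)-3-chloro-5-hydroxy-5-[(2Z)-oct-2-en-1-yl]-2-oxocyclopent-3-en-1-ylidene]hept-5-enoate | CCCCC/C=C\C[C@@]1(O)C=C(Cl)C(=O)/C1=C/C=C\CCCC(=O)OC | intermediate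
27 | acetic anhydride | CC(=O)OC(C)=O | starting material
28 | methyl (5Z,7E)-7-[(5R)-5-acetoxy-3-chloro-5-[(2Z)-oct-2-en-1-yl]-2-oxocyclopent-3-en-1-ylidene]hept-5-enoate | CCCCC/C=C\C[C@@]1(OC(C)=O)C=C(Cl)C(=O)/C1=C/C=C\CCCC(=O)OC | target

**Step count and risks**

Total steps: 12. Longest linear sequence: 10 (steps 1–6 and 9–12); steps 7 and 8 make the side-chain aldehyde.

Steps most likely to fail:

1. Step 5 (proposed new method). Rhodium may insert into the C–Cl bond or form a chlorovinylidene and die as a chloride complex. Chloride may be lost from the first hydrometalation adduct. The catalyst may discriminate the two arms poorly, or decarbonylate the aldehyde. Fallback (chirality from the pool, no hydroacylation, known reaction types only): it sets out from allylmagnesium bromide 2, which is added at −78 °C in THF to commercial (R)-4-(tert-butyldimethylsilyloxy)cyclopent-2-en-1-one, 1,2 and anti to the silyloxy group, to give (1S,4R)-1-allyl-4-(tert-butyldimethylsilyloxy)cyclopent-2-en-1-ol F1. MOMCl 5 with iPr2NEt gives (1R,4S)-4-allyl-1-(tert-butyldimethylsilyloxy)-4-(methoxymethoxy)cyclopent-2-ene F2. Bu4NF frees (1R,4S)-4-allyl-4-(methoxymethoxy)cyclopent-2-en-1-ol F3. MnO2 oxidises it to (4S)-4-allyl-4-(methoxymethoxy)cyclopent-2-en-1-one F4, which erases the pool stereocentre and keeps the new one. Weitz–Scheffer epoxidation (H2O2, NaOH, MeOH, 0 °C) attacks only the enone double bond and gives 4-allyl-4-(methoxymethoxy)-6-oxabicyclo[3.1.0]hexan-2-one F5. LiCl/AcOH in THF opens the epoxide at the α-carbon to 4-allyl-2-chloro-3-hydroxy-4-(methoxymethoxy)cyclopentan-1-one F6, which loses water on warming in the same medium to give (4S)-4-allyl-2-chloro-4-(methoxymethoxy)cyclopent-2-en-1-one F7. Ozonolysis of the allyl group (O3, CH2Cl2, −78 °C; PPh3) comes back to the route at 12.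

2. Step 6. The basic ylide may enolise the keto aldehyde (loss of the MOM-oxy group by β-elimination, self-aldol) or attack the enone carbonyl. Fallback (temporary change of oxidation level): it sets out from 12. Luche reduction (NaBH4, CeCl3·7H2O, EtOH/H2O, −15 °C), which reduces a ketone while the aldehyde is masked in situ, gives 2-[(1R)-3-chloro-4-hydroxy-1-(methoxymethoxy)cyclopent-2-en-1-yl]acetaldehyde F8 (both carbinol epimers, the cis one as its lactol). The Wittig reaction with an excess of ylide 14 then meets no ketone and gives (4S)-2-chloro-4-(methoxymethoxy)-4-[(2Z)-oct-2-en-1-yl]cyclopent-2-en-1-ol F9. Dess–Martin oxidation of the allylic alcohol comes back to the route at 15.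

3. Step 11. The Lewis acid and the HBr formed may ionise the tertiary allylic C–O bond, isomerise the 5Z or 7E double bond, or add bromide to the cross-conjugated dienone. Fallback (deprotection before the dienone exists): it sets out from aldol adduct 20. Bromodimethylborane 24 (CH2Cl2, −78 °C) converts the acetal into the bromomethyl ether of the aldol adduct F10, which NaHCO3 work-up hydrolyses to methyl (5Z)-7-[(5S)-3-chloro-5-hydroxy-5-[(2Z)-oct-2-en-1-yl]-2-oxocyclopent-3-en-1-yl]-7-hydroxyhept-5-enoate F11. Acetic anhydride 27, DMAP and Et3N acetylate the secondary hydroxyl to the 7-acetate of the diol F12, which eliminates acetic acid (E1cB) in the flask. This comes back to the route at 26, and under the same conditions 26 is acetylated to 28 as in step 12.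

Further compounds
F1 | step 5 | (1S,4R)-1-allyl-4-(tert-butyldimethylsilyloxy)cyclopent-2-en-1-ol | C=CC[C@@]1(O)C=C[C@H](O[Si](C)(C)C(C)(C)C)C1
F2 | step 5 | (1R,4S)-4-allyl-1-(tert-butyldimethylsilyloxy)-4-(methoxymethoxy)cyclopent-2-ene | C=CC[C@@]1(OCOC)C=C[C@H](O[Si](C)(C)C(C)(C)C)C1
F3 | step 5 | (1R,4S)-4-allyl-4-(methoxymethoxy)cyclopent-2-en-1-ol | C=CC[C@@]1(OCOC)C=C[C@H](O)C1
F4 | step 5 | (4S)-4-allyl-4-(methoxymethoxy)cyclopent-2-en-1-one | C=CC[C@@]1(OCOC)C=CC(=O)C1
F5 | step 5 | 4-allyl-4-(methoxymethoxy)-6-oxabicyclo[3.1.0]hexan-2-one (carbinol carbon as in F4, epoxide face not controlled) | C=CC[C@@]1(OCOC)C2OC2C(=O)C1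
F6 | step 5 | 4-allyl-2-chloro-3-hydroxy-4-(methoxymethoxy)cyclopentan-1-one (carbinol carbon as in F4) | C=CC[C@@]1(OCOC)C(O)C(Cl)C(=O)C1
F7 | step 5 | (4S)-4-allyl-2-chloro-4-(methoxymethoxy)cyclopent-2-en-1-one | C=CC[C@@]1(OCOC)C=C(Cl)C(=O)C1
F8 | step 6 | 2-[(1R)-3-chloro-4-hydroxy-1-(methoxymethoxy)cyclopent-2-en-1-yl]acetaldehyde (carbinol epimers) | O=CC[C@@]1(OCOC)C=C(Cl)C(O)C1
F9 | step 6 | (4S)-2-chloro-4-(methoxymethoxy)-4-[(2Z)-oct-2-en-1-yl]cyclopent-2-en-1-ol (carbinol epimers) | CCCCC/C=C\C[C@@]1(OCOC)C=C(Cl)C(O)C1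
F10 | step 11 | bromomethyl ether of the aldol adduct | CCCCC/C=C\C[C@@]1(OCBr)C=C(Cl)C(=O)C1C(O)/C=C\CCCC(=O)OC
F11 | step 11 | methyl (5Z)-7-[(5S)-3-chloro-5-hydroxy-5-[(2Z)-oct-2-en-1-yl]-2-oxocyclopent-3-en-1-yl]-7-hydroxyhept-5-enoate | CCCCC/C=C\C[C@@]1(O)C=C(Cl)C(=O)C1C(O)/C=C\CCCC(=O)OC
F12 | step 11 | 7-acetate of the diol | CCCCC/C=C\C[C@@]1(O)C=C(Cl)C(=O)C1C(OC(C)=O)/C=C\CCCC(=O)OC
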